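The target is made from a bis-2H-chromene by hydrogenation of the two pyran C3=C4 bonds, so both heterocycles can be built at the chromene oxidation level.
Key disconnection: both pyran rings of this bis-chromene are opened in one operation, the pyran on ring B at C2–C3 and the pyran on ring A at C4–C4a, leading back to an acyclic diyne with an ortho-ethynyl aryl isopropyl ether on ring B and an aryl 1,1-dimethylpropargyl ether on ring A.
Enabling feature: in the pyran fused to ring B, C2 bears O1 and two methyl groups, so it is the methine carbon of an isopropyl aryl ether; its tertiary C–H is hydridic and stands 1,5 to C4 (the benzylic carbon on C4a, ortho to O1), so a hydride shift from C2 to an activated alkyne carbon at C4 makes C2 an oxocarbenium carbon and C3 a nucleophilic vinyl-metal carbon, which then join.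
The dihydrochalcone backbone comes from Hoesch acylation of phloroglucinol (symmetric, one regioisomer) with a 3-arylpropanenitrile; the alkyne on ring B is introduced by Sonogashira coupling and the propargyl ether on ring A by alkylation of the only phenol not hydrogen-bonded to the ketone.
Order of ring formation: pyran on ring A first (room temperature), pyran on ring B second (80 °C), both in one flask with one gold catalyst; the two benzene rings come from the starting materials.

Key step: step 7

Remark: the target has no stereocentre, so no stereocontrol is needed; ring A is the acylated phloroglucinol ring, ring B the other benzene ring, both pyran rings are numbered as in chroman (O1, C2, C3, C4, C4a to C8a), and 3-(4-hydroxyphenyl)propanenitrile and phloroglucinol are taken to be commercial.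

Step 1
Reactants: 1 3-(4-hydroxyphenyl)propanenitrile
Product: 2 3-(4-hydroxy-3-iodophenyl)propanenitrile
Conditions: NIS (1.0 equiv), TsOH·H2O (10 mol%), MeCN, 0 °C to rt
Reagents that add atoms: N-iodosuccinimide, O=C1CCC(=O)N1I
Why: Electrophilic aromatic iodination (SEAr) should go ortho to the hydroxyl group because the para position carries the side chain, and one equivalent of NIS at low temperature limits di-iodination.

Step 2
Reactants: 2 3-(4-hydroxy-3-iodophenyl)propanenitrile
Product: 3 3-(3-iodo-4-isopropoxyphenyl)propanenitrile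
Conditions: 2-bromopropane, K2CO3, DMF, 60 °C
Reagents that add atoms: 2-bromopropane, CC(C)Br
Why: Williamson ether synthesis: the phenoxide (made more acidic by the ortho-iodine) should be alkylated by the secondary bromide in DMF, while carbonate is too weak to deprotonate the position next to the nitrile.

Step 3
Reactants: 3 3-(3-iodo-4-isopropoxyphenyl)propanenitrile; 4 phloroglucinol
Product: 6 3-(3-iodo-4-isopropoxyphenyl)-1-(2,4,6-trihydroxyphenyl)propan-1-one, via ketiminium chloride 5 (not isolated)
Conditions: ZnCl2, HCl (g), Et2O, 0 °C; then H2O, 100 °C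
Reagents that add atoms: water, O
Why: Houben–Hoesch acylation: the nitrilium species formed from 3 should attack the very electron-rich, threefold-symmetric phloroglucinol (only one regioisomer possible), the protonated ketimine 5 deactivates the ring against a second acylation, and hot water hydrolyses it to the ketone while the aryl iodide and the isopropyl ether are left alone.

Step 4
Reactants: 6 3-(3-iodo-4-isopropoxyphenyl)-1-(2,4,6-trihydroxyphenyl)propan-1-one
Product: 7 3-[4-isopropoxy-3-(trimethylsilylethynyl)phenyl]-1-(2,4,6-trihydroxyphenyl)propan-1-one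
Conditions: ethynyltrimethylsilane, PdCl2(PPh3)2 (2 mol%), CuI (4 mol%), Et3N, THF (degassed), 45 °C
Reagents that add atoms: ethynyltrimethylsilane, C#C[Si](C)(C)C
Why: Sonogashira coupling: oxidative addition of the aryl iodide to zerovalent palladium and transfer of the copper acetylide should proceed in the presence of free phenols, and the silyl cap allows only one coupling per alkyne.

Step 5
Reactants: 7 3-[4-isopropoxy-3-(trimethylsilylethynyl)phenyl]-1-(2,4,6-trihydroxyphenyl)propan-1-one
Product: 8 1-[2,6-dihydroxy-4-(2-methylbut-3-yn-2-yloxy)phenyl]-3-[4-isopropoxy-3-(trimethylsilylethynyl)phenyl]propan-1-one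
Conditions: 3-chloro-3-methylbut-1-yne (1.2 equiv), K2CO3 (1.1 equiv), KI, CuI (cat.), acetone, 50 °C
Reagents that add atoms: 3-chloro-3-methylbut-1-yne, CC(C)(Cl)C#C
Why: Copper-assisted Williamson-type O-alkylation with a tertiary propargylic chloride: of the three phenols only the 4-OH para to the ketone is not tied up in a hydrogen bond to the carbonyl and it is the most acidic, so one equivalent of carbonate should direct the alkylation there, and the silyl alkyne is inert in aprotic acetone.

Step 6
Reactants: 8 1-[2,6-dihydroxy-4-(2-methylbut-3-yn-2-yloxy)phenyl]-3-[4-isopropoxy-3-(trimethylsilylethynyl)phenyl]propan-1-one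
Product: 9 1-[2,6-dihydroxy-4-(2-methylbut-3-yn-2-yloxy)phenyl]-3-(3-ethynyl-4-isopropoxyphenyl)propan-1-one
Conditions: K2CO3, MeOH/THF, rt; then aq. NH4Cl
Reagents that add atoms: none
Why: Base-mediated protiodesilylation of an alkynylsilane: methoxide attacks silicon and the acetylide is protonated by methanol, while the ethers, the ketone and the propargyl ether are inert to K2CO3/MeOH at room temperature.

Step 7
Reactants: 9 1-[2,6-dihydroxy-4-(2-methylbut-3-yn-2-yloxy)phenyl]-3-(3-ethynyl-4-isopropoxyphenyl)propan-1-one
Product: 11 1-(5,7-dihydroxy-2,2-dimethyl-2H-chromen-6-yl)-3-(2,2-dimethyl-2H-chromen-6-yl)propan-1-one, via ring-A monochromene 10 (not isolated)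
Conditions: [(2-biphenylyl)(t-Bu)2PAu(NCMe)]SbF6 (5 mol%), 4 Å MS, ClCH2CH2Cl (0.02 M), rt, then 80 °C
Reagents that add atoms: none
Why: Proposed new method: at room temperature the cationic monovalent gold catalyst activates the propargyl-ether alkyne and the pyran on ring A closes by the known 6-endo-dig hydroarylation of aryl propargyl ethers (C4–C4a bond) to give 10; on heating, gold then activates the arylacetylene of ring B, the tertiary, oxygen-activated C–H of the isopropyl ether delivers hydride through a six-membered transition state to the internal alkyne carbon (future C4), and the resulting aryl-oxocarbenium carbon C2 is captured by the vinyl-gold carbon C3, which forms the C2–C3 bond and releases the catalyst. The closest known reaction type is the platinum- or gold-catalysed 1,5-hydride shift/cyclization (hydroalkylation) of alkynes by ether α-C–H bonds, together with the Lewis-acid internal-redox closure of ortho-alkoxybenzylidene malonates to chromans; new here is an aryl isopropyl ether as donor with an ortho-ethynyl acceptor, so that the ether oxygen becomes a ring atom. The pyran on ring A closes 6-endo-dig (arene carbon onto the alkyne) and the pyran on ring B closes by attack of the gold-bearing C3 on the oxocarbenium carbon C2, 6-endo-trig with respect to the O1=C2 bond. No stereocentre is formed, because each C2 carries two methyl groups. The step needs hydride delivery to the internal alkyne carbon and six- rather than five-membered closure: the internal carbon is the one 1,5 to the C–H bond and the one that best bears positive charge (benzylic and ortho to the alkoxy group), anti addition of hydride and gold leaves the C3–Au bond cis to the arene and pointing at C2, and bond formation at C3 places the developing charge at C4 where the arene and O1 stabilise it; in ring A both ortho carbons are equivalent by symmetry. Reversible attack of the ether oxygen on the alkyne is unproductive because an isopropyl group does not migrate, and the para-alkyl substituent keeps the ether oxygen electron-rich enough to support the oxocarbenium ion.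

Step 8
Reactants: 11 1-(5,7-dihydroxy-2,2-dimethyl-2H-chromen-6-yl)-3-(2,2-dimethyl-2H-chromen-6-yl)propan-1-one
Product: 12 1-(5,7-dihydroxy-2,2-dimethylchroman-6-yl)-3-(2,2-dimethylchroman-6-yl)propan-1-one
Conditions: H2 (1 atm), Pd/C (10 wt%), EtOAc, rt
Reagents that add atoms: none
Why: Heterogeneous catalytic hydrogenation: the two cis-disubstituted styrene-type C3=C4 bonds should be saturated at 1 atm over Pd/C, while the hydrogen-bonded aryl ketone and the aryl C–O bonds are not reduced under these conditions; no stereocentre arises.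

Compound list
1 | 3-(4-hydroxyphenyl)propanenitrile | N#CCCc1ccc(O)cc1 | starting material
2 | 3-(4-hydroxy-3-iodophenyl)propanenitrile | N#CCCc1ccc(O)c(I)c1 | intermediate
3 | 3-(3-iodo-4-isopropoxyphenyl)propanenitrile | N#CCCc1ccc(OC(C)C)c(I)c1 | intermediate
4 | phloroglucinol (benzene-1,3,5-triol) | Oc1cc(O)cc(O)c1 | starting material
5 | 3-(3-iodo-4-isopropoxyphenyl)-1-(2,4,6-trihydroxyphenyl)propan-1-iminium chloride (ketiminium chloride, formed in the flask in step 3) | [NH2+]=C(CCc1ccc(OC(C)C)c(I)c1)c1c(O)cc(O)cc1O.[Cl-] | intermediate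
6 | 3-(3-iodo-4-isopropoxyphenyl)-1-(2,4,6-trihydroxyphenyl)propan-1-one | O=C(CCc1ccc(OC(C)C)c(I)c1)c1c(O)cc(O)cc1O | intermediate
7 | 3-[4-isopropoxy-3-(trimethylsilylethynyl)phenyl]-1-(2,4,6-trihydroxyphenyl)propan-1-one | O=C(CCc1ccc(OC(C)C)c(C#C[Si](C)(C)C)c1)c1c(O)cc(O)cc1O | intermediate
8 | 1-[2,6-dihydroxy-4-(2-methylbut-3-yn-2-yloxy)phenyl]-3-[4-isopropoxy-3-(trimethylsilylethynyl)phenyl]propan-1-one | O=C(CCc1ccc(OC(C)C)c(C#C[Si](C)(C)C)c1)c1c(O)cc(OC(C)(C)C#C)cc1O | intermediate
9 | 1-[2,6-dihydroxy-4-(2-methylbut-3-yn-2-yloxy)phenyl]-3-(3-ethynyl-4-isopropoxyphenyl)propan-1-one | O=C(CCc1ccc(OC(C)C)c(C#C)c1)c1c(O)cc(OC(C)(C)C#C)cc1O | intermediate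
10 | 1-(5,7-dihydroxy-2,2-dimethyl-2H-chromen-6-yl)-3-(3-ethynyl-4-isopropoxyphenyl)propan-1-one (ring-A monochromene, formed in the flask in step 7) | O=C(CCc1ccc(OC(C)C)c(C#C)c1)c1c(O)cc2OC(C)(C)C=Cc2c1O | intermediate
11 | 1-(5,7-dihydroxy-2,2-dimethyl-2H-chromen-6-yl)-3-(2,2-dimethyl-2H-chromen-6-yl)propan-1-one | O=C(CCc1ccc2OC(C)(C)C=Cc2c1)c1c(O)cc2OC(C)(C)C=Cc2c1O | intermediate
12 | 1-(5,7-dihydroxy-2,2-dimethylchroman-6-yl)-3-(2,2-dimethylchroman-6-yl)propan-1-one (CNP0080574.0) | CC1(C)CCc2cc(CCC(=O)c3c(O)cc4c(c3O)CCC(C)(C)O4)ccc2O1 | target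

Total step count: 8. Longest linear sequence: 8 steps (from 1 to 12).

Steps most likely to fail

Step 7 (the proposed method). The hydride transfer from the aryl ether C–H may be too slow, so that the gold-activated arylacetylene is diverted into hydration or oligomerisation. The vinyl-gold intermediate may also close through its other carbon to a five-membered ring, or the ether oxygen may add to the alkyne with loss of propene. The fallback uses known chemistry and keeps the C2–C3 ring closure, but with a doubly activated alkene as hydride acceptor; it sets out from 3 and comes back to the route at 12. Reductive carbonylation of 3 (PdCl2(PPh3)2, CO 1 atm, Et3SiH, Na2CO3, DMF, 80 °C) should give 3-(3-formyl-4-isopropoxyphenyl)propanenitrile F1. Knoevenagel condensation with Meldrum's acid (piperidinium acetate cat., EtOH, rt) gives 5-[[5-(2-cyanoethyl)-2-isopropoxyphenyl]methylidene]-2,2-dimethyl-1,3-dioxane-4,6-dione F2. Sc(OTf)3 (10 mol%) in ClCH2CH2Cl at 80 °C then triggers the Lewis-acid internal redox reaction: 1,5-hydride shift from the isopropyl C–H to the benzylidene carbon, followed by closure of the Meldrum's acid enolate carbon onto the oxocarbenium carbon. This should give the spiro compound 6-(2-cyanoethyl)-2,2,2',2'-tetramethylspiro[chromane-3,5'-[1,3]dioxane]-4',6'-dione F3. Heating in aqueous pyridine (100 °C) opens the dioxanedione with loss of acetone and carbon dioxide to racemic 6-(2-cyanoethyl)-2,2-dimethylchroman-3-carboxylic acid F4. Hydrodecarboxylation (9-mesityl-10-phenylacridinium tetrafluoroborate cat., PhSSPh cat., i-Pr2NEt cat., CF3CH2OH, blue light; or Barton decarboxylation) gives 3-(2,2-dimethylchroman-6-yl)propanenitrile F5. Hoesch reaction of F5 with 4 under the conditions of step 3 passes through 3-(2,2-dimethylchroman-6-yl)-1-(2,4,6-trihydroxyphenyl)propan-1-iminium chloride F6 to 3-(2,2-dimethylchroman-6-yl)-1-(2,4,6-trihydroxyphenyl)propan-1-one F7. O-Propargylation as in step 5 gives 1-[2,6-dihydroxy-4-(2-methylbut-3-yn-2-yloxy)phenyl]-3-(2,2-dimethylchroman-6-yl)propan-1-one F8. The known gold-catalysed 6-endo-dig hydroarylation (first stage of step 7, rt) gives 1-(5,7-dihydroxy-2,2-dimethyl-2H-chromen-6-yl)-3-(2,2-dimethylchroman-6-yl)propan-1-one F9, and hydrogenation as in step 8 gives 12.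

Step 5. C-Alkylation of the electron-rich acylphloroglucinol ring, alkylation of a second (chelated) phenol or elimination of the tertiary chloride may outrun mono-O-alkylation. The fallback builds the pyran on ring A without any O-alkylation; it sets out from 7 and comes back to the route at 10. Condensation of 7 with 3-methylbut-2-enal (ethylenediammonium diacetate cat., toluene, 110 °C) proceeds by C-alkylation at a ring carbon between two oxygens, dehydration to an ortho-quinone methide and oxa-6π electrocyclization. Closure is expected on the oxygen para to the ketone, because the two ortho hydroxyl groups stay hydrogen-bonded to the carbonyl. This should give 1-(5,7-dihydroxy-2,2-dimethyl-2H-chromen-6-yl)-3-[4-isopropoxy-3-(trimethylsilylethynyl)phenyl]propan-1-one F10. Desilylation (K2CO3, MeOH, rt) gives 10, which is then heated with the gold catalyst as in the second stage of step 7 to give 11.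

Step 3. The isopropyl ether may be cleaved by HCl/ZnCl2, or the reaction may stall before C-acylation (imidate formation at oxygen, poor solubility of the nitrilium salt). The fallback reverses the polarity, with a nucleophilic arene and an electrophilic side chain; it sets out from 3 and 4 and comes back to the route at 6. Compound 4 is converted to 1,3,5-tris(methoxymethoxy)benzene F11 (NaH, MOMCl, DMF, 0 °C). Compound 3 is reduced to 3-(3-iodo-4-isopropoxyphenyl)propanal F12 (DIBAL-H, toluene, −78 °C; then aq. HCl). F11 is lithiated between two MOM ethers (n-BuLi, THF, 0 °C) to 2,4,6-tris(methoxymethoxy)phenyllithium F13, which adds to F12 at −78 °C to give racemic 3-(3-iodo-4-isopropoxyphenyl)-1-[2,4,6-tris(methoxymethoxy)phenyl]propan-1-ol F14. Dess–Martin oxidation (CH2Cl2, rt) gives 3-(3-iodo-4-isopropoxyphenyl)-1-[2,4,6-tris(methoxymethoxy)phenyl]propan-1-one F15, and HCl in MeOH (50 °C) removes the three MOM groups to give 6.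

Further compounds
F1 | step 7 | 3-(3-formyl-4-isopropoxyphenyl)propanenitrile | N#CCCc1ccc(OC(C)C)c(C=O)c1
F2 | step 7 | 5-[[5-(2-cyanoethyl)-2-isopropoxyphenyl]methylidene]-2,2-dimethyl-1,3-dioxane-4,6-dione | N#CCCc1ccc(OC(C)C)c(C=C2C(=O)OC(C)(C)OC2=O)c1
F3 | step 7 | 6-(2-cyanoethyl)-2,2,2',2'-tetramethylspiro[chromane-3,5'-[1,3]dioxane]-4',6'-dione | N#CCCc1ccc2OC(C)(C)C3(Cc2c1)C(=O)OC(C)(C)OC3=O
F4 | step 7 | racemic 6-(2-cyanoethyl)-2,2-dimethylchroman-3-carboxylic acid | N#CCCc1ccc2OC(C)(C)C(C(=O)O)Cc2c1
F5 | step 7 | 3-(2,2-dimethylchroman-6-yl)propanenitrile | N#CCCc1ccc2OC(C)(C)CCc2c1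
F6 | step 7 | 3-(2,2-dimethylchroman-6-yl)-1-(2,4,6-trihydroxyphenyl)propan-1-iminium chloride | [NH2+]=C(CCc1ccc2OC(C)(C)CCc2c1)c1c(O)cc(O)cc1O.[Cl-]
F7 | step 7 | 3-(2,2-dimethylchroman-6-yl)-1-(2,4,6-trihydroxyphenyl)propan-1-one | O=C(CCc1ccc2OC(C)(C)CCc2c1)c1c(O)cc(O)cc1O
F8 | step 7 | 1-[2,6-dihydroxy-4-(2-methylbut-3-yn-2-yloxy)phenyl]-3-(2,2-dimethylchroman-6-yl)propan-1-one | O=C(CCc1ccc2OC(C)(C)CCc2c1)c1c(O)cc(OC(C)(C)C#C)cc1O
F9 | step 7 | 1-(5,7-dihydroxy-2,2-dimethyl-2H-chromen-6-yl)-3-(2,2-dimethylchroman-6-yl)propan-1-one | O=C(CCc1ccc2OC(C)(C)CCc2c1)c1c(O)cc2OC(C)(C)C=Cc2c1O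
F10 | step 5 | 1-(5,7-dihydroxy-2,2-dimethyl-2H-chromen-6-yl)-3-[4-isopropoxy-3-(trimethylsilylethynyl)phenyl]propan-1-one | O=C(CCc1ccc(OC(C)C)c(C#C[Si](C)(C)C)c1)c1c(O)cc2OC(C)(C)C=Cc2c1O
F11 | step 3 | 1,3,5-tris(methoxymethoxy)benzene | COCOc1cc(OCOC)cc(OCOC)c1
F12 | step 3 | 3-(3-iodo-4-isopropoxyphenyl)propanal | O=CCCc1ccc(OC(C)C)c(I)c1
F13 | step 3 | 2,4,6-tris(methoxymethoxy)phenyllithium | [Li]c1c(OCOC)cc(OCOC)cc1OCOC
F14 | step 3 | racemic 3-(3-iodo-4-isopropoxyphenyl)-1-[2,4,6-tris(methoxymethoxy)phenyl]propan-1-ol | OC(CCc1ccc(OC(C)C)c(I)c1)c1c(OCOC)cc(OCOC)cc1OCOC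
F15 | step 3 | 3-(3-iodo-4-isopropoxyphenyl)-1-[2,4,6-tris(methoxymethoxy)phenyl]propan-1-one | O=C(CCc1ccc(OC(C)C)c(I)c1)c1c(OCOC)cc(OCOC)cc1OCOC
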